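**Conventions.** Atom numbering of the target: five-membered ring C1(CH3)–C2–C3–C4(OH)(iPr)–C5; seven-membered ring C5–C6(O-acyl)–C7–C8(CH3)–C9–C10–C1; epoxide on C8–C9. β is the face of the C1 methyl group, α the opposite face. Compound numbers 1–18 are those of the compound list after the steps.

**Assumption:** in step 2 the oxocarbenium ion formed on ring opening is hydrolysed by water, so the carbonyl oxygen of 5 comes from water and the methoxy group leaves as methanol.

## Analysis of the target

The target is a daucane sesquiterpenoid ester: a trans-fused hydroazulene with a 3,4-dimethoxybenzoate on C6, a tertiary alcohol on C4 and an epoxide across C8–C9. It has six stereocentres, (1R,4R,5S,6S,8R,9S): the C1 methyl and the C4 hydroxyl lie on the β face, while H5, the C6 ester oxygen, the epoxide oxygen and the isopropyl group lie on the α face. C1 is an all-carbon quaternary centre next to the ring-fusion methine C5, and C4–C5–C6 has the pattern of an aldol followed by a 1,3-anti reduction. Sensitive groups are the trisubstituted epoxide (acid opens it, and the C4 hydroxyl can reach C8 from the β face), the tertiary alcohol (it dehydrates once C6 is a carbonyl), and any C6 ketone on the way, which is β,γ-unsaturated to C8=C9 and conjugates easily. The hard points are the seven-membered ring, the quaternary centre, the trans ring fusion and the control of C4 relative to C1. The route rests on one observation: the seven-membered ring without C5 (C6–C7–C8–C9–C10–C1) is the ring of 2,5-dimethylanisole, with the oxygen on C6, the methyl groups on C1 and C8, and C8=C9 as the double bond that survives Birch reduction. C5 can then be inserted between C6 and C1 as a carbene carbon.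

## Retrosynthetic reasoning

**C6–O ester bond (18 ⇒ 16 + 17).** The ester is cut first because it would not survive the reductions that build the core. In 16 the secondary C6 hydroxyl is the only acylable position, since the C4 hydroxyl is tertiary. Forward, a carbodiimide coupling under non-acidic conditions must esterify a hindered alcohol without touching the epoxide.

**C8–O and C9–O bonds (16 ⇒ 15).** The epoxide goes back to the C8=C9 alkene of diol 15. It is placed after the reduction so that the α hydroxyl at C6, homoallylic to the alkene, can deliver the oxidant to the α face, which the β methyl on C1 also leaves open. It is placed late because it is the most acid-sensitive group.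

**C6–H bond (15 ⇒ 14).** The secondary alcohol comes from the C6 ketone of 14. The C4 hydroxyl sits on the β face, so a hydride delivered from it reaches the β face of C6 and leaves the oxygen α. An external hydride would be expected on the open α face and would give the wrong epimer.

**C4–C5 bond (14 ⇒ 12, through 13).** The β-hydroxy ketone is an aldol retron; cutting C4–C5 opens the five-membered ring to a cycloheptenone with a ketone side chain on C1. This cut removes two stereocentres at once and makes the ring α-carbon C5 the nucleophile. Base cannot be used, because C7 is both α and allylic and would be deprotonated first, with migration of the double bond. A bromine on C5 solves this: reductive cleavage of the C5–Br bond of 12 gives the C5 enolate 13 and no other, without base. A base-generated bromo enolate is avoided for a second reason: its aldolate would close to an epoxide. Forward, a metal bridging the two oxygens should place the C4 oxygen cis to C6; the trans ring fusion must come with it.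

**C1–C2 bond (12 ⇒ 11 ⇒ 5 + 8).** Without the chain, C1 is the β-carbon of an enone and the C5 bromine is the α-bromine of bromo enone 5. The chain arrives as Grignard reagent 9, made from bromo ketal 8, which is one step from vinyl ketone 6. The side-chain ketone is masked as a ketal through the organometallic step and released in 11 → 12. This step makes the quaternary centre and fixes the absolute configuration, so it must be a catalytic enantioselective conjugate addition.

**C5–C6 and C5–C1 bonds (5 ⇒ 2 + 3, through 4).** A seven-membered enone with a bromine on the carbon between the carbonyl and the alkene carbon is the signature of a dihalocyclopropane ring opening. Removing C5 with its bromine and restoring the C6–C1 bond gives enol ether 2 and bromoform 3. Two skeletal bonds and the seven-membered ring are gained in one operation, with the oxygen, both methyl groups and C8=C9 already in place. Forward, the carbene from 3 must choose the enol ether double bond, and the skipped dienone must be released without dehydrobromination or conjugation.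

**Aromatic ring (2 ⇒ 1).** Diene 2 is the Birch product of 2,5-dimethylanisole 1: the two unsubstituted, para-related positions (C7 and C10) take up hydrogen and the three donor groups stay on sp2 carbons.

## Alternatives that were turned down

**Alternative 1:** Disconnection of the C3–C4 bond of the five-membered ring, with the seven-membered ring closed afterwards.
- Key step: [Rh(BINAP)]ClO4, with the catalyst enantiomer chosen for the required group selection, inserts into the formyl C–H bond of the divinyl aldehyde A2, (2S)-3-ethenyl-3-methyl-2-[(1S)-2-(2-methyl-1,3-dioxolan-2-yl)-1-(triethylsilyloxy)ethyl]pent-4-enal, and adds it across one of the two vinyl groups on the prochiral C1. This gives cyclopentanone A1, (2S,3R)-3-ethenyl-3-methyl-2-[(1S)-2-(2-methyl-1,3-dioxolan-2-yl)-1-(triethylsilyloxy)ethyl]cyclopentan-1-one, and keeps the second vinyl group for the larger ring.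
- For: the quaternary centre is set by group selection; C5 and C6 come from an acyclic aldol; an isopropyl nucleophile would add to the C4 ketone of A1 anti to the large C5 substituent, which is the C4/C5 relationship of the target. On the control of C4 relative to C1 and C5 this plan is stronger than the chosen one, which depends on the facial course of a ring closure.
- Against: A2 is an α-branched β-silyloxy aldehyde that can epimerise, eliminate and decarbonylate on rhodium. The choice between the vinyl groups is a matched/mismatched problem with two existing stereocentres. A2 needs a long enantioselective preparation. After A1 the seven-membered ring must still be closed against medium-ring entropy.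
- Comparison: clearly longer. The chosen strategy gives up secure C4 control and offers the complete seven-membered carbocycle, with its oxygen, both methyl groups and C8=C9, two steps from a commercial arene.

**Alternative 2:** Disconnection of the C1–CH3 bond; the angular methyl is delivered from the C4 oxygen.
- Key step: Bu3SnH/AIBN converts the bromomethylsilyl ether A4 (the O-bromomethyldimethylsilyl ether of the C4 tertiary allylic alcohol of a hydroazulene with a tetrasubstituted C1=C5 bond and a 6β silyl ether) into an α-silyl radical. It attacks C1 in a 6-endo mode, and the C5 radical then abstracts hydrogen to give the siloxane-bridged trans-fused A3. Protodesilylation would later reveal the methyl group, and C6 would have to be inverted.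
- For: the tether guarantees that the C1 methyl is cis to the C4 hydroxyl, the relationship least secure in the chosen route, and the ring fusion is decided by a hydrogen-atom transfer anti to the new bond. On this point it is stronger.
- Against: the radical must form a quaternary centre at a fully substituted alkene carbon in the 6-endo mode, while 5-exo attack on C5 and simple reduction compete. A4 already contains the whole bicycle with C4 and C6 set, so the real construction problems move into a long preparation. C6 costs an inversion, and the absolute configuration must come from elsewhere.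
- Comparison: the chosen route makes the quaternary centre by a polar, catalyst-controlled addition to an activated alkene and reaches the ring system in far fewer steps, at the price of a less certain C4/C1 relationship.

**Alternative 3:** Disconnection of the C1–C10 bond together with a temporary C5–C9 bond.
- Key step: irradiation at 350 nm of cyclopentenone A6, 2-[(1S,4R)-1-(tert-butyldimethylsilyloxy)-4-methoxy-4-methylhex-5-en-1-yl]-3-methylcyclopent-2-en-1-one, joins C5–C9 and C1–C10 and gives the tricyclic photoadduct A5. Cleavage of the C5–C9 bond next to the ketone, presumably with loss of the C8 methoxy group, would then open the seven-membered ring and create C8=C9.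
- For: the quaternary C1 and the seven-membered ring arise without a medium-ring closure; the regiochemistry of a three-atom tether is reliable; C5 becomes an enolate protonation and C4 an addition to a cyclopentanone anti to the C6-bearing substituent. In the handling of C4 and C5 it is at least as good as the chosen route.
- Against: the facial selectivity of the cycloaddition rests only on the C6 silyloxy stereocentre in a flexible tether. The fragmentation must choose C5–C9 over C5–C1. The isopropyl nucleophile must add to a hindered, enolisable ketone. A6 is itself a multi-step target.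
- Comparison: longer overall, and its absolute configuration depends on a stoichiometric chiral building block. The chosen route sets C1 by catalysis and has the shorter path to the bicycle.

Key step: step 2

## Route

Step 1
Reactants: 1 2,5-dimethylanisole
Product: 2 1-methoxy-2,5-dimethylcyclohexa-1,4-diene
Conditions: Li, NH3 (l), t-BuOH, THF, −78 → −33 °C
Reagents that add atoms: none
Why: Birch reduction of an alkoxyarene: the radical anion is protonated at the two unsubstituted, para-related positions (C7 and C10), so the methoxy and both methyl groups stay on sp2 carbons and the non-conjugated diene results; no stereocentre is formed.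

Step 2
Reactants: 2 1-methoxy-2,5-dimethylcyclohexa-1,4-diene, 3 bromoform
Product: 5 2-bromo-3,6-dimethylcyclohepta-2,5-dien-1-one, via dibromocyclopropane 4 (not isolated)
Conditions: KOt-Bu, 3 (1.05 equiv), pentane, −30 → 0 °C; then AgNO3, CaCO3, acetone–H2O, 0 °C → rt, dark
Reagents that add atoms: water, O
Why: KOt-Bu deprotonates 3 and α-elimination gives dibromocarbene, an electrophilic singlet carbene that adds in a concerted [2+1] manner to the tetrasubstituted, oxygen-bearing C6=C1 bond of 2 faster than to the trisubstituted C8=C9 bond. In 4 the silver ion takes the bromide syn to the six-membered ring while the C6–C1 bond opens by an orbital-symmetry-allowed disrotatory process, the methoxy group stabilising the allyl cation as an oxocarbenium ion. Water captures this ion and loss of methanol gives ketone 5, in which the former carbene carbon C5 lies between C6 and C1 (new bonds C5–C6 and C5–C1). The closest known reaction type is dihalocarbene addition to Birch-derived 1-methoxycyclohexa-1,4-dienes followed by silver- or heat-induced opening of the 1-alkoxy-7,7-dihalonorcarane to a 2-halocycloheptenone. The three-membered ring closes by cheletropic [2+1] addition; the seven-membered ring arises not by cyclisation but by cleavage of the shared bond of the bicyclo[4.1.0] system. No stereocentre is formed. The step needs chemoselectivity for the enol ether, secured by its higher electron density, one equivalent of 3 and low temperature. It also needs the skipped dienone to survive, secured by the carbonate buffer and the absence of strong base after the carbene stage.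

Step 3
Reactants: 6 4-methylpent-1-en-3-one
Product: 8 2-(2-bromoethyl)-5,5-dimethyl-2-(propan-2-yl)-1,3-dioxane, via bromo ketone 7 (not isolated)
Conditions: HBr (g), CH2Cl2, 0 °C; then 2,2-dimethylpropane-1,3-diol, HC(OEt)3, p-TsOH (cat.), rt
Reagents that add atoms: hydrogen bromide, Br; 2,2-dimethylpropane-1,3-diol, OCC(C)(C)CO
Why: Conjugate addition of HBr to the enone gives β-bromo ketone 7, which is ketalised at once under water-scavenging conditions so that it cannot lose HBr again; this is the established preparation of β-halo ketals from vinyl ketones. The 1,3-dioxane is chosen because its Grignard reagent is stable; no stereocentre is formed.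

Step 4
Reactants: 5 2-bromo-3,6-dimethylcyclohepta-2,5-dien-1-one, 8 2-(2-bromoethyl)-5,5-dimethyl-2-(propan-2-yl)-1,3-dioxane
Product: 11 (3R)-2-bromo-3-[2-(5,5-dimethyl-2-(propan-2-yl)-1,3-dioxan-2-yl)ethyl]-3,6-dimethylcyclohept-5-en-1-one (both C2 epimers), via Grignard reagent 9 (not isolated), via magnesium bromoenolate 10 (not isolated)
Conditions: 8, Mg, THF, rt; then 5, Cu(OTf)2 (5 mol %), chiral hydroxyalkyl N-mesitylimidazolinium salt (NHC precursor, 6 mol %), Et2O, −30 °C; AcOH, −78 °C
Reagents that add atoms: none
Why: Proposed new method: copper-catalysed asymmetric conjugate addition of a functionalised Grignard reagent to a 2-bromo-3-methylcycloheptenone; the carbene-bound alkylcopper species forms a π-complex with the enone and transfers the alkyl group to C1 from the face fixed by the chiral carbene (ligand enantiomer chosen to give R), the bromine lowering the LUMO to offset the extra substitution, and enolate 10 is protonated cold to 11, whose C5 epimers are both usable; the closest known reaction types are copper–carbene-catalysed additions of Grignard reagents to 3-methylcyclohept-2-enone giving quaternary centres and copper-catalysed asymmetric additions of dialkylzincs to 2-halocycloalkenones.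

Step 5
Reactants: 11 (3R)-2-bromo-3-[2-(5,5-dimethyl-2-(propan-2-yl)-1,3-dioxan-2-yl)ethyl]-3,6-dimethylcyclohept-5-en-1-one
Product: 12 (3R)-2-bromo-3,6-dimethyl-3-(4-methyl-3-oxopentyl)cyclohept-5-en-1-one (both C2 epimers)
Conditions: 1 M aq. HCl, THF, 0 °C → rt
Reagents that add atoms: water, O
Why: Acid-catalysed ketal hydrolysis; cold dilute acid and a short reaction time are chosen so that neither the α-bromo ketone nor the β,γ-unsaturated ring ketone isomerises, and C1 is not affected.

Step 6
Reactants: 12 (3R)-2-bromo-3,6-dimethyl-3-(4-methyl-3-oxopentyl)cyclohept-5-en-1-one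
Product: 14 (3R,3aR,8aR)-3-hydroxy-6,8a-dimethyl-3-(propan-2-yl)-2,3,3a,5,8,8a-hexahydroazulen-4(1H)-one, via samarium enolate 13 (not isolated)
Conditions: SmI2 (2.1 equiv), THF, −78 → 0 °C; pH 7 buffer
Reagents that add atoms: none
Why: Intramolecular Reformatsky-type aldol: SmI2 reduces the α-bromo ketone much faster than either ketone and gives the C5 enolate 13 regiospecifically and without base. The trivalent samarium bridges the enolate oxygen and the C4 carbonyl, so the C4 oxygen should end cis to C6 and the isopropyl group trans to it. The ketone–ketone aldolate is left to equilibrate on warming towards the trans-fused chelate with H5 anti to the C1 methyl; this last element is the least secure.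

Step 7
Reactants: 14 (3R,3aR,8aR)-3-hydroxy-6,8a-dimethyl-3-(propan-2-yl)-2,3,3a,5,8,8a-hexahydroazulen-4(1H)-one
Product: 15 (3R,3aS,4S,8aR)-6,8a-dimethyl-3-(propan-2-yl)-1,2,3,3a,4,5,8,8a-octahydroazulene-3,4-diol
Conditions: Me4NBH(OAc)3, MeCN–AcOH, −20 °C → rt
Reagents that add atoms: none
Why: Saksena–Evans directed reduction: the C4 hydroxyl exchanges onto boron and the hydride is delivered intramolecularly to the β face of the C6 carbonyl, which should give the 6α (S) alcohol, anti to the C4 hydroxyl.

Step 8
Reactants: 15 (3R,3aS,4S,8aR)-6,8a-dimethyl-3-(propan-2-yl)-1,2,3,3a,4,5,8,8a-octahydroazulene-3,4-diol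
Product: 16 (3R,3aS,4S,6R,7S,8aR)-6,7-epoxy-6,8a-dimethyl-3-(propan-2-yl)decahydroazulene-3,4-diol
Conditions: VO(acac)2 (5 mol %), t-BuOOH, CH2Cl2, 0 °C → rt
Reagents that add atoms: tert-butyl hydroperoxide, CC(C)(C)OO
Why: Hydroxyl-directed vanadium-catalysed epoxidation: the homoallylic C6 hydroxyl binds the vanadium peroxide and delivers oxygen to the α face of C8=C9, the face that the β angular methyl also leaves open, which should set C8 (R) and C9 (S).

Step 9
Reactants: 16 (3R,3aS,4S,6R,7S,8aR)-6,7-epoxy-6,8a-dimethyl-3-(propan-2-yl)decahydroazulene-3,4-diol, 17 3,4-dimethoxybenzoic acid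
Product: 18 (3R,3aS,4S,6R,7S,8aR)-6,7-epoxy-3-hydroxy-6,8a-dimethyl-3-(propan-2-yl)decahydroazulen-4-yl 3,4-dimethoxybenzoate
Conditions: DCC, DMAP, CH2Cl2, rt → 40 °C
Reagents that add atoms: none
Why: Steglich esterification: only the secondary C6 hydroxyl is acylated, the tertiary C4 hydroxyl being inert, and the non-acidic medium spares the epoxide; no stereocentre is touched.

## Compound list

1 | 2,5-dimethylanisole | COc1cc(C)ccc1C | starting material
2 | 1-methoxy-2,5-dimethylcyclohexa-1,4-diene | COC1=C(C)CC=C(C)C1 | intermediate
3 | bromoform | BrC(Br)Br | starting material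
4 | 7,7-dibromo-1-methoxy-3,6-dimethylbicyclo[4.1.0]hept-3-ene (racemic, cis-fused, not isolated) | COC12CC(C)=CCC1(C)C2(Br)Br | intermediate
5 | 2-bromo-3,6-dimethylcyclohepta-2,5-dien-1-one | CC1=CCC(C)=C(Br)C(=O)C1 | intermediate
6 | 4-methylpent-1-en-3-one | CC(C)C(=O)C=C | starting material
7 | 1-bromo-4-methylpentan-3-one (not isolated) | CC(C)C(=O)CCBr | intermediate
8 | 2-(2-bromoethyl)-5,5-dimethyl-2-(propan-2-yl)-1,3-dioxane | CC(C)C1(CCBr)OCC(C)(C)CO1 | intermediate
9 | {2-[5,5-dimethyl-2-(propan-2-yl)-1,3-dioxan-2-yl]ethyl}magnesium bromide (not isolated) | CC(C)C1(CC[Mg]Br)OCC(C)(C)CO1 | intermediate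
10 | bromomagnesium (3R)-2-bromo-3-[2-(5,5-dimethyl-2-(propan-2-yl)-1,3-dioxan-2-yl)ethyl]-3,6-dimethylcyclohepta-1,5-dien-1-olate (not isolated) | Br[Mg]OC1=C(Br)[C@](C)(CCC2(C(C)C)OCC(C)(C)CO2)CC=C(C)C1 | intermediate
11 | (3R)-2-bromo-3-[2-(5,5-dimethyl-2-(propan-2-yl)-1,3-dioxan-2-yl)ethyl]-3,6-dimethylcyclohept-5-en-1-one (both C2 epimers) | O=C1C(Br)[C@](C)(CCC2(C(C)C)OCC(C)(C)CO2)CC=C(C)C1 | intermediate
12 | (3R)-2-bromo-3,6-dimethyl-3-(4-methyl-3-oxopentyl)cyclohept-5-en-1-one (both C2 epimers) | O=C1C(Br)[C@](C)(CCC(=O)C(C)C)CC=C(C)C1 | intermediate
13 | diiodosamarium (3R)-3,6-dimethyl-3-(4-methyl-3-oxopentyl)cyclohepta-1,5-dien-1-olate (not isolated) | I[Sm](I)OC1=C[C@](C)(CCC(=O)C(C)C)CC=C(C)C1 | intermediate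
14 | (3R,3aR,8aR)-3-hydroxy-6,8a-dimethyl-3-(propan-2-yl)-2,3,3a,5,8,8a-hexahydroazulen-4(1H)-one | O=C1CC(C)=CC[C@@]2(C)CC[C@@](O)(C(C)C)[C@H]12 | intermediate
15 | (3R,3aS,4S,8aR)-6,8a-dimethyl-3-(propan-2-yl)-1,2,3,3a,4,5,8,8a-octahydroazulene-3,4-diol | O[C@H]1CC(C)=CC[C@@]2(C)CC[C@@](O)(C(C)C)[C@H]12 | intermediate
16 | (3R,3aS,4S,6R,7S,8aR)-6,7-epoxy-6,8a-dimethyl-3-(propan-2-yl)decahydroazulene-3,4-diol | O[C@H]1C[C@@]2(C)O[C@H]2C[C@@]2(C)CC[C@@](O)(C(C)C)[C@H]12 | intermediate
17 | 3,4-dimethoxybenzoic acid | COc1ccc(C(=O)O)cc1OC | starting material
18 | (3R,3aS,4S,6R,7S,8aR)-6,7-epoxy-3-hydroxy-6,8a-dimethyl-3-(propan-2-yl)decahydroazulen-4-yl 3,4-dimethoxybenzoate | COc1ccc(C(=O)O[C@H]2C[C@@]3(C)O[C@H]3C[C@@]3(C)CC[C@@](O)(C(C)C)[C@H]23)cc1OC | target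

## Step count and least certain steps

Total step count: 9. Longest linear sequence: 8 steps (1, 2, 4, 5, 6, 7, 8, 9, from 1); step 3 is a one-step branch.

**Step 4 (Proposed new method).**
- Most likely failure: the Grignard reagent acts as a base at C10 or C7, followed by loss of bromide and aromatisation, or it exchanges with the vinylic bromide instead of adding. Face discrimination at a tetrasubstituted alkene may also be poor.
- Fallback in known chemistry, setting out from 5: hydrodebromination with Bu3SnH and Pd(PPh3)4 (zerovalent palladium) gives 3,6-dimethylcyclohepta-2,5-dien-1-one F1, a β-methylcycloheptenone of the class for which the Cu(OTf)2/carbene-catalysed addition of Grignard reagents is established. Addition of 9 under the conditions of step 4 and trapping of the enolate with Me3SiCl gives the trimethylsilyl enol ether F2. Bromination of F2 with NBS in THF at −78 °C returns to the route at 11.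

**Step 2 (key step).**
- Most likely failure: carbene addition at C8=C9 as well, and, after ring opening, elimination of HBr with aromatisation or migration of C8=C9 into conjugation, both of which start from enolisation of the new ketone.
- Fallback, setting out from 2 and 3: the cyclopropane 4 is isolated by filtration and opened with AgNO3 in dry methanol buffered with 2,6-lutidine, so that the cation is trapped as the non-enolisable 1-bromo-7,7-dimethoxy-2,5-dimethylcyclohepta-1,4-diene F3. Mild hydrolysis of F3 on wet silica gel with oxalic acid returns to the route at 5.

**Step 6.**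
- Most likely failure: poor facial selectivity at C5. If the chain closes from its pseudo-axial position onto the near face of the enolate, the ring fusion is cis; because chelation ties C4 to C5, C4 is then also wrong relative to C1, and epimerising C5 cannot repair it. β-Elimination of the tertiary aldol is a second risk.
- Fallback, setting out from 12: the closure is run without regard to configuration and the crude aldol is dehydrated with DBU in toluene to (8aR)-6,8a-dimethyl-3-(propan-2-yl)-2,5,8,8a-tetrahydroazulen-4(1H)-one F4. Reduction with NaBH4/CeCl3·7H2O, hydride arriving anti to the angular methyl, gives the 6β allylic alcohol F5. VO(acac)2/t-BuOOH epoxidises syn to that hydroxyl to the 4β,5β-epoxy 6β-alcohol F6. Dess–Martin oxidation gives the 4β,5β-epoxy ketone F7. SmI2 in THF–MeOH cleaves the C5–O bond, which leaves the 4β hydroxyl; the C5 enolate is protonated and, if needed, equilibrated to the trans-fused ketone. The sequence returns at 14.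

**Step 7.**
- Most likely failure: slow exchange of the tertiary hydroxyl onto boron, so that reduction is incomplete or external hydride attacks the open α face; acid-promoted dehydration of the aldol is also possible.
- Fallback with a covalent tether, setting out from 14: silylation with iPr2SiHCl, Et3N and DMAP gives the 4-O-diisopropylsilyl ether F8. SnCl4 at −78 °C promotes intramolecular hydrosilylation from the β face to the cyclic diisopropylsilylene acetal F9. HF·pyridine cleaves it and returns to the route at 15.

**Step 8.**
- Most likely failure: loss of the epoxide by Lewis-acid-promoted transannular attack of the C4 hydroxyl on C8, or sluggish and unselective oxygen transfer because the directing hydroxyl is only homoallylic.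
- Fallback, setting out from 15: the order is reversed. Esterification with 17 (DCC, DMAP) gives the 6-O-(3,4-dimethoxybenzoyl) ester of 15, F10. Epoxidation with dimethyldioxirane in acetone at 0 °C, under steric control by the β angular methyl and without any Lewis acid, returns at 18.

## Further compounds

F1 | step 4 | 3,6-dimethylcyclohepta-2,5-dien-1-one | CC1=CC(=O)CC(C)=CC1
F2 | step 4 | {[(3R)-3-[2-(5,5-dimethyl-2-(propan-2-yl)-1,3-dioxan-2-yl)ethyl]-3,6-dimethylcyclohepta-1,5-dien-1-yl]oxy}trimethylsilane | C[Si](C)(C)OC1=C[C@](C)(CCC2(C(C)C)OCC(C)(C)CO2)CC=C(C)C1
F3 | step 2 | 1-bromo-7,7-dimethoxy-2,5-dimethylcyclohepta-1,4-diene | COC1(OC)CC(C)=CCC(C)=C1Br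
F4 | step 6 | (8aR)-6,8a-dimethyl-3-(propan-2-yl)-2,5,8,8a-tetrahydroazulen-4(1H)-one | O=C1CC(C)=CC[C@@]2(C)CCC(C(C)C)=C12
F5 | step 6 | (4R,8aR)-6,8a-dimethyl-3-(propan-2-yl)-1,2,4,5,8,8a-hexahydroazulen-4-ol (6β alcohol, syn to the C1 methyl) | O[C@@H]1CC(C)=CC[C@@]2(C)CCC(C(C)C)=C12
F6 | step 6 | 4β,5β-epoxy 6β-alcohol of the same skeleton (epoxide across C4–C5 and hydroxyl at C6, both syn to the C1 methyl; C8=C9 retained) | O[C@@H]1CC(C)=CC[C@@]2(C)CC[C@]3(C(C)C)O[C@]123
F7 | step 6 | 4β,5β-epoxy 6-ketone of the same skeleton (epoxide across C4–C5 syn to the C1 methyl; C8=C9 retained) | O=C1CC(C)=CC[C@@]2(C)CC[C@]3(C(C)C)O[C@]123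
F8 | step 7 | (3R,3aR,8aR)-3-[di(propan-2-yl)silyloxy]-6,8a-dimethyl-3-(propan-2-yl)-2,3,3a,5,8,8a-hexahydroazulen-4(1H)-one | O=C1CC(C)=CC[C@@]2(C)CC[C@@](O[SiH](C(C)C)C(C)C)(C(C)C)[C@H]12
F9 | step 7 | cyclic di(propan-2-yl)silylene acetal of diol 15 (silicon bridging the C4 and C6 oxygens) | CC(C)[Si]3(C(C)C)O[C@H]1CC(C)=CC[C@@]2(C)CC[C@@](O3)(C(C)C)[C@H]12
F10 | step 8 | (3R,3aS,4S,8aR)-3-hydroxy-6,8a-dimethyl-3-(propan-2-yl)-1,2,3,3a,4,5,8,8a-octahydroazulen-4-yl 3,4-dimethoxybenzoate | COc1ccc(C(=O)O[C@H]2CC(C)=CC[C@@]3(C)CC[C@@](O)(C(C)C)[C@H]23)cc1OC
A1 | alternative 1 | (2S,3R)-3-ethenyl-3-methyl-2-[(1S)-2-(2-methyl-1,3-dioxolan-2-yl)-1-(triethylsilyloxy)ethyl]cyclopentan-1-one | C=C[C@@]1(C)CCC(=O)[C@@H]1[C@@H](O[Si](CC)(CC)CC)CC1(C)OCCO1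
A2 | alternative 1 | (2S)-3-ethenyl-3-methyl-2-[(1S)-2-(2-methyl-1,3-dioxolan-2-yl)-1-(triethylsilyloxy)ethyl]pent-4-enal | O=C[C@@H](C(C)(C=C)C=C)[C@@H](O[Si](CC)(CC)CC)CC1(C)OCCO1
A3 | alternative 2 | siloxane-bridged trans-fused hydroazulene (dimethylsilylene-methylene bridge from the C4 oxygen to C1, H5 anti to the C1–CH2 bond, 6β tert-butyldimethylsilyl ether, C8=C9 retained) | C[Si]1(C)O[C@@]2(C(C)C)CC[C@]3(C1)CC=C(C)C[C@@H](O[Si](C)(C)C(C)(C)C)[C@@H]23
A4 | alternative 2 | (bromomethyl)dimethylsilyl ether of the C4 tertiary alcohol of the hydroazulene with a tetrasubstituted C1=C5 bond, 6β tert-butyldimethylsilyl ether and C8=C9 | BrC[Si](C)(C)O[C@@]1(C(C)C)CCC2=C1[C@H](O[Si](C)(C)C(C)(C)C)CC(C)=CC2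
A5 | alternative 3 | tricyclic photoadduct (cyclopentanone, cyclobutane and cyclopentane sharing C5; methyl on C1, methoxy and methyl on C8, tert-butyldimethylsilyl ether on C6) | O=C1CC[C@]2(C)C[C@H]3[C@](C)(OC)C[C@H](O[Si](C)(C)C(C)(C)C)[C@@]123
A6 | alternative 3 | 2-[(1S,4R)-1-(tert-butyldimethylsilyloxy)-4-methoxy-4-methylhex-5-en-1-yl]-3-methylcyclopent-2-en-1-one | O=C1CCC(C)=C1[C@@H](O[Si](C)(C)C(C)(C)C)C[C@@](C)(OC)C=C
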